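The pyrrole is cut at N1–C2 and C4–C5: N1 and the acetyl-bearing C5 come from aminoacetone, while C2 (with its ester), C3 and C4 (each with an indol-3-yl group) come from a 3,4-diaryl-2-oxobut-3-enoate. The key step exploits two features of this ring: the acetyl group on C5 acidifies the CH2 next to N1, and the ester on C2 makes the C2 ketone the most electrophilic carbon. Imine formation, six-electron closure of the 2-azapentadienyl anion and dehydrogenation then deliver the fully substituted pyrrole in one pot. The precursor is the E enone methyl 2-oxo-3,4-bis(1-tosylindol-3-yl)but-3-enoate, built from one aldehyde by azlactone and Knoevenagel chemistry.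

Key step: step 6

Remark on the chemistry: the enone precursor is taken as the E isomer (keto ester trans to the C4 indolyl group), the isomer expected under thermodynamic control; the ring closure does not depend on this geometry. The sp3 centres of transient intermediates are left undefined because the oxidation erases them.

Step 1
Reactants: 1 indole-3-carboxaldehyde; 2 p-toluenesulfonyl chloride
Product: 3 1-tosyl-1H-indole-3-carbaldehyde
Conditions: Et3N, 4-(dimethylamino)pyridine (cat.), CH2Cl2, 0 °C to rt
Reagents that add atoms: none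
Why: N-sulfonylation of the indole N–H, which the 3-formyl group makes acidic, is a standard protection under nucleophilic catalysis, and the sulfonyl group restores the electrophilicity of the aldehyde for the two condensations that follow.

Step 2
Reactants: 3 1-tosyl-1H-indole-3-carbaldehyde; 4 N-acetylglycine
Product: 6 (4Z)-2-methyl-4-[(1-tosyl-1H-indol-3-yl)methylidene]-1,3-oxazol-5(4H)-one, via 2-methyl-1,3-oxazol-5(4H)-one 5 (not isolated)
Conditions: Ac2O, NaOAc, 100 °C
Reagents that add atoms: none
Why: In this Erlenmeyer–Plöchl azlactone synthesis acetic anhydride cyclodehydrates N-acetylglycine to oxazolone 5, whose acidic ring CH2 condenses with the non-enolisable aldehyde in a Perkin-type aldol–dehydration to the thermodynamically preferred Z alkylidene azlactone, while the N-tosyl group is inert to acetate.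

Step 3
Reactants: 6 (4Z)-2-methyl-4-[(1-tosyl-1H-indol-3-yl)methylidene]-1,3-oxazol-5(4H)-one
Product: 8 2-oxo-3-(1-tosyl-1H-indol-3-yl)propanoic acid, via acetamidoacrylic acid 7 (not isolated)
Conditions: 3 M aq. HCl, AcOH, reflux, N2
Reagents that add atoms: water (O)
Why: Acid hydrolysis of an Erlenmeyer azlactone should open the activated lactone to enamide acid 7 and then, by protonation at the β-carbon and hydrolysis of the N-acyliminium ion, release the arylpyruvic acid, the N-sulfonylindole being stable to aqueous acid.

Step 4
Reactants: 8 2-oxo-3-(1-tosyl-1H-indol-3-yl)propanoic acid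
Product: 9 methyl 2-oxo-3-(1-tosyl-1H-indol-3-yl)propanoate
Conditions: MeOH, H2SO4 (cat.), rt to 50 °C
Reagents that add atoms: methanol (CO)
Why: Fischer esterification of an α-keto acid, whose carboxyl group is activated by the neighbouring carbonyl, should proceed under mild acid catalysis without touching the tosyl group or the largely enolised keto function.

Step 5
Reactants: 9 methyl 2-oxo-3-(1-tosyl-1H-indol-3-yl)propanoate; 3 1-tosyl-1H-indole-3-carbaldehyde
Product: 10 methyl (E)-2-oxo-3,4-bis(1-tosyl-1H-indol-3-yl)but-3-enoate
Conditions: piperidine (cat.), AcOH (cat.), toluene, reflux, Dean–Stark trap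
Reagents that add atoms: none
Why: In this Knoevenagel condensation the enol of 9 should add to the piperidinium iminium ion of 3 and the Mannich adduct should lose piperidine by E1cB, a path that avoids a free β-hydroxy ester able to lactonise, with water removal driving the equilibrium to the E enone as in α-aryl chalcones made the same way.

Step 6
Reactants: 10 methyl (E)-2-oxo-3,4-bis(1-tosyl-1H-indol-3-yl)but-3-enoate; 11 aminoacetone hydrochloride
Product: 14 methyl 5-acetyl-3,4-bis(1-tosyl-1H-indol-3-yl)-1H-pyrrole-2-carboxylate, via azadiene imine 12 (not isolated), via 1-pyrroline 13 (not isolated)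
Conditions: 11 (1.5 equiv), NaOAc, 4 Å molecular sieves, MeCN, rt; DBU, rt to 60 °C; then DDQ, 0 °C to rt
Reagents that add atoms: none
Why: Aminoacetone, released slowly from its hydrochloride by the acetate buffer, should condense at the ester-activated C2 ketone of 10 to give 1-azadiene 12; DBU then deprotonates the methylene flanked by the imine nitrogen and the acetyl group, the resulting 2-azapentadienyl anion (C5–N1–C2–C3–C4) closes thermally between C5 and C4, protonation of the cyclic 1-azaallyl anion gives pyrroline 13, and DDQ removes two hydrogens to aromatise. The closest known reaction type is the base-mediated 1,5-electrocyclization of imines formed from enones and glycine esters, aminoacetonitrile or α-amino ketones, followed by oxidation to pyrroles. The only ring formed, the pyrrole, closes by a disrotatory six-electron electrocyclization of a five-atom anion, which sidesteps the unfavourable 5-endo-trig geometry of a stepwise Michael closure and tolerates either alkene geometry because both can reach the s-cis azadiene. No stereocentre remains, since the sp3 carbons of 13 are erased by the dehydrogenation. The step needs site selectivity in the first condensation (imine at C2, not aza-Michael addition at C4 or self-condensation of aminoacetone); this is secured by the high electrophilicity of the α-keto ester carbonyl, by the crowded, doubly aryl-substituted C3=C4 bond and by the low standing concentration of free amine. The two N-tosyl groups keep the C4 terminus electron-poor and shield the neighbouring indoles from DDQ-induced oxidative coupling at their C2 positions.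

Step 7
Reactants: 14 methyl 5-acetyl-3,4-bis(1-tosyl-1H-indol-3-yl)-1H-pyrrole-2-carboxylate
Product: 15 methyl 5-acetyl-3,4-di(1H-indol-3-yl)-1H-pyrrole-2-carboxylate
Conditions: Cs2CO3, THF/MeOH (2:1), rt to 50 °C
Reagents that add atoms: none
Why: Nucleophilic N-desulfonylation of indoles by methoxide generated from Cs2CO3 in methanol is a mild known deprotection in which methanolysis of the methyl ester is degenerate and the acetylpyrrole, held as its unreactive pyrrolide anion, should stay untouched.

Compound list
1 | indole-3-carboxaldehyde | O=Cc1c[nH]c2ccccc12 | starting material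
2 | p-toluenesulfonyl chloride | Cc1ccc(S(=O)(=O)Cl)cc1 | starting material
3 | 1-tosyl-1H-indole-3-carbaldehyde | O=Cc1cn(S(=O)(=O)c2ccc(C)cc2)c2ccccc12 | intermediate
4 | N-acetylglycine | CC(=O)NCC(=O)O | starting material
5 | 2-methyl-1,3-oxazol-5(4H)-one (formed in the flask, not isolated) | CC1=NCC(=O)O1 | intermediate
6 | (4Z)-2-methyl-4-[(1-tosyl-1H-indol-3-yl)methylidene]-1,3-oxazol-5(4H)-one | CC1=N/C(=C\c2cn(S(=O)(=O)c3ccc(C)cc3)c3ccccc23)C(=O)O1 | intermediate
7 | (Z)-2-acetamido-3-(1-tosyl-1H-indol-3-yl)prop-2-enoic acid (not isolated) | CC(=O)N/C(=C\c1cn(S(=O)(=O)c2ccc(C)cc2)c2ccccc12)C(=O)O | intermediate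
8 | 2-oxo-3-(1-tosyl-1H-indol-3-yl)propanoic acid (keto form drawn, largely enolised) | O=C(O)C(=O)Cc1cn(S(=O)(=O)c2ccc(C)cc2)c2ccccc12 | intermediate
9 | methyl 2-oxo-3-(1-tosyl-1H-indol-3-yl)propanoate (keto form drawn, largely enolised) | COC(=O)C(=O)Cc1cn(S(=O)(=O)c2ccc(C)cc2)c2ccccc12 | intermediate
10 | methyl (E)-2-oxo-3,4-bis(1-tosyl-1H-indol-3-yl)but-3-enoate | COC(=O)C(=O)/C(=C/c1cn(S(=O)(=O)c2ccc(C)cc2)c2ccccc12)c1cn(S(=O)(=O)c2ccc(C)cc2)c2ccccc12 | intermediate
11 | aminoacetone hydrochloride | CC(=O)CN.Cl | starting material
12 | methyl (3E)-2-[(2-oxopropyl)imino]-3,4-bis(1-tosyl-1H-indol-3-yl)but-3-enoate (not isolated; C=N geometry mobile) | COC(=O)C(=NCC(C)=O)/C(=C/c1cn(S(=O)(=O)c2ccc(C)cc2)c2ccccc12)c1cn(S(=O)(=O)c2ccc(C)cc2)c2ccccc12 | intermediate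
13 | methyl 2-acetyl-3,4-bis(1-tosyl-1H-indol-3-yl)-3,4-dihydro-2H-pyrrole-5-carboxylate (not isolated; diastereomer mixture, in equilibrium with its enamine tautomer) | COC(=O)C1=NC(C(C)=O)C(c2cn(S(=O)(=O)c3ccc(C)cc3)c3ccccc23)C1c1cn(S(=O)(=O)c2ccc(C)cc2)c2ccccc12 | intermediate
14 | methyl 5-acetyl-3,4-bis(1-tosyl-1H-indol-3-yl)-1H-pyrrole-2-carboxylate | COC(=O)c1[nH]c(C(C)=O)c(-c2cn(S(=O)(=O)c3ccc(C)cc3)c3ccccc23)c1-c1cn(S(=O)(=O)c2ccc(C)cc2)c2ccccc12 | intermediate
15 | methyl 5-acetyl-3,4-di(1H-indol-3-yl)-1H-pyrrole-2-carboxylate | COC(=O)c1[nH]c(C(C)=O)c(-c2c[nH]c3ccccc23)c1-c1c[nH]c2ccccc12 | target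

Total step count: 7. Longest linear sequence: 7 steps (1 → 3 → 6 → 8 → 9 → 10 → 14 → 15); aldehyde 3 enters twice, so there is no separate branch.

Steps most likely to fail

Step 6. The amine may be consumed by self-condensation or add to C4 in a conjugate sense before the imine forms, or the azaallyl anion may only undergo a prototropic shift (transamination) without closing the ring. The fallback sets out from 10 and 11 and comes back at 13, and so at 14. It makes C4–C5 by an intermolecular Michael addition and N1–C2 by a later cyclocondensation. Transimination of 11 with benzophenone imine (CH2Cl2, rt) should give 1-[(diphenylmethylidene)amino]propan-2-one F1. Its stabilised carbanion (Cs2CO3, MeCN, 0 °C) should add to C4 of 10, as O'Donnell-type Schiff bases add to enones, giving methyl 5-[(diphenylmethylidene)amino]-2,6-dioxo-3,4-bis(1-tosyl-1H-indol-3-yl)heptanoate F2. Aqueous HCl in THF should cleave the benzophenone imine to methyl 5-amino-2,6-dioxo-3,4-bis(1-tosyl-1H-indol-3-yl)heptanoate hydrochloride F3. On neutralisation with NaHCO3 the amine should condense with the C2 ketone to pyrroline 13, and DDQ as in step 6 should then give 14.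

Step 5. An aldol-type adduct may lactonise onto the methyl ester to a hydroxybutenolide, the hindered and strongly enolised keto ester may condense sluggishly, or a second molecule of 9 may add to the enone. The fallback sets out from 3 and comes back at 10. It installs the C3 indolyl group by cross-coupling, not by condensation, and bypasses steps 2 to 5. Wittig olefination of 3 with methyl 2-oxo-3-(triphenylphosphoranylidene)propanoate (toluene, 80 °C) should give methyl (E)-2-oxo-4-(1-tosyl-1H-indol-3-yl)but-3-enoate F4. Br2 in CH2Cl2 at 0 °C should give methyl 3,4-dibromo-2-oxo-4-(1-tosyl-1H-indol-3-yl)butanoate F5, which Et3N should dehydrobrominate in the same flask to methyl (Z)-3-bromo-2-oxo-4-(1-tosyl-1H-indol-3-yl)but-3-enoate F6. Suzuki–Miyaura coupling of F6 with commercially available (1-tosyl-1H-indol-3-yl)boronic acid (Pd(PPh3)4, zerovalent palladium, K3PO4, 1,4-dioxane, 80 °C) should proceed with retention of alkene geometry and give E enone 10.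

Step 3. Hot aqueous acid may decarboxylate or oxidatively degrade the arylpyruvic acid, or hydrolysis may stop at the enamide. The fallback sets out from 3 and comes back at 9, bypassing steps 2 to 4. Horner–Wadsworth–Emmons olefination of 3 with methyl 2-[(tert-butyldimethylsilyl)oxy]-2-(dimethoxyphosphoryl)acetate (LiHMDS, THF, −78 °C to rt) should give methyl 2-[(tert-butyldimethylsilyl)oxy]-3-(1-tosyl-1H-indol-3-yl)prop-2-enoate F7 as an alkene isomer mixture. Cleavage of this silyl enol ether (CsF, AcOH, MeCN, rt) should release keto ester 9 without an acid hydrolysis step.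

Further compounds
F1 | step 6 | 1-[(diphenylmethylidene)amino]propan-2-one | CC(=O)CN=C(c1ccccc1)c1ccccc1
F2 | step 6 | methyl 5-[(diphenylmethylidene)amino]-2,6-dioxo-3,4-bis(1-tosyl-1H-indol-3-yl)heptanoate (diastereomer mixture) | COC(=O)C(=O)C(c1cn(S(=O)(=O)c2ccc(C)cc2)c2ccccc12)C(c1cn(S(=O)(=O)c2ccc(C)cc2)c2ccccc12)C(N=C(c1ccccc1)c1ccccc1)C(C)=O
F3 | step 6 | methyl 5-amino-2,6-dioxo-3,4-bis(1-tosyl-1H-indol-3-yl)heptanoate hydrochloride (diastereomer mixture) | COC(=O)C(=O)C(c1cn(S(=O)(=O)c2ccc(C)cc2)c2ccccc12)C(c1cn(S(=O)(=O)c2ccc(C)cc2)c2ccccc12)C(N)C(C)=O.Cl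
F4 | step 5 | methyl (E)-2-oxo-4-(1-tosyl-1H-indol-3-yl)but-3-enoate | COC(=O)C(=O)/C=C/c1cn(S(=O)(=O)c2ccc(C)cc2)c2ccccc12
F5 | step 5 | methyl 3,4-dibromo-2-oxo-4-(1-tosyl-1H-indol-3-yl)butanoate (diastereomer mixture) | COC(=O)C(=O)C(Br)C(Br)c1cn(S(=O)(=O)c2ccc(C)cc2)c2ccccc12
F6 | step 5 | methyl (Z)-3-bromo-2-oxo-4-(1-tosyl-1H-indol-3-yl)but-3-enoate | COC(=O)C(=O)/C(Br)=C/c1cn(S(=O)(=O)c2ccc(C)cc2)c2ccccc12
F7 | step 3 | methyl 2-[(tert-butyldimethylsilyl)oxy]-3-(1-tosyl-1H-indol-3-yl)prop-2-enoate (alkene isomer mixture) | COC(=O)C(O[Si](C)(C)C(C)(C)C)=Cc1cn(S(=O)(=O)c2ccc(C)cc2)c2ccccc12
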